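The data were computed on assumed constants; noise was put on by code.

The constant I read from the earlier runs is the selectivity factor, E made per Z made at equal D and G: the first north-east reading gives

s = 0.596,

and the first east reading, with half the D, gives 0.590. I work with fractions left, d of the D charge and g of the G charge, so the next J goes to E rather than Z with odds w·d/g, where

w = s · (D charge)/(G charge) = 1.49,

the odds at full charges.

| flask | J | D | G | remark | time |
|---|---|---|---|---|---|
| north-east | 0.14 M | 0.35 M | 0.14 M | run made earlier |  |
| east | 0.14 M | 0.17 M | 0.14 M | run made earlier |  |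
| west | 0.14 M | 0.70 M | 0.14 M | run made earlier |  |
| south | 0.14 M | 0.35 M | 0.21 M | run made earlier |  |
| gamma | 0.14 M | 0.350 M | 0.140 M | everything together at the start | 2.5 min |
| alpha | 0.14 M (fed, over 2.0 min) | 0.350 M | 0.140 M | all else is in the flask from the start; the feed brings no volume worth counting | 2.5 min |
| epsilon | 0.14 M | 0.350 M (fed, over 2.0 min) | 0.140 M | all else is in the flask from the start; the feed brings no volume worth counting | 2.5 min |

north-east run (percent of the J charged)

| time / s | E / % | Z / % |
|---|---|---|
| 25.0 | 38.3 | 25.7 |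
| 50.0 | 49.1 | 32.4 |
| 60.0 | 51.6 | 34.9 |
| 90.0 | 55.2 | 37.4 |

east run (percent of the J charged)

| time / min | E / % | Z / % |
|---|---|---|
| 0.417 | 21.0 | 29.3 |
| 1.00 | 30.2 | 43.5 |
| 2.00 | 35.0 | 52.8 |
| 3.00 | 36.1 | 56.9 |

west run (percent of the J charged)

| time / min | E / % | Z / % |
|---|---|---|
| 0.833 | 71.9 | 21.9 |
| 1.50 | 75.0 | 23.3 |
| 2.50 | 75.9 | 23.2 |
| 3.00 | 76.5 | 23.4 |

south run (percent of the J charged)

| time / min | E / % | Z / % |
|---|---|---|
| 0.250 | 27.6 | 27.7 |
| 0.500 | 37.8 | 38.1 |
| 1.33 | 46.5 | 47.8 |
| 3.00 | 47.9 | 50.9 |

(readings scatter by 0.3 percentage points)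

- which flask leads in share of E in E plus Z ("all alike" within 1.5 percentage points) (gamma / alpha / epsilon / all alike)
- share of E in E plus Z at the end, gamma
- share of E in E plus Z at the end, alpha
- share of E in E plus Z at the end, epsilon

- the earlier runs were read with a standard deviation of 0.3 percentage points

Gamma repeats the north-east charges, so I follow it in slow motion. In the first instants d/g stands at its starting value, and by 25.0 s the readings show 64.0% of the J turned. From 50.0 s to 90.0 s the gains in E and Z give, as a reading,

d/g = 0.819,

less than the 1.22 that E and Z account for at 60.0 s, so I take D to be leaving by some other way as well. By 90.0 s the readings leave 7.40% of the J unturned, so I expect gamma to hold about the 59.6% read at that time. Alpha's J comes in over 2.0 min, longer than the 25.0 s of the north-east run's first reading, so I price it at the late ratio and reckon 55.0%.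

The forecast differs from me on alpha: gamma 59.8%, alpha 59.8%, epsilon 32%, with gamma named, on the ground that “Feeding J leaves this D/G path unchanged, so alpha ≈ gamma, a practical tie”.

The flasks give gamma 59.1%, alpha 51.5% and epsilon 35.6%, so gamma leads.

    J + D → E (k = 0.0900 M⁻¹ s⁻¹)
    G + D → Q (k = 0.0230 M⁻¹ s⁻¹)
    D → L (k = 0.00860 s⁻¹)
    J + G → Z (k = 0.150 M⁻¹ s⁻¹)

In gamma, by 1.25 min, J was down to 10.4% while w·d/g stood at 1.18. In alpha, at the end of the feed at 2.00 min, the flask held 0.184 M of L and 0.0489 M of Q, and w·d/g stood at 0.845 with 37.7% of the J unreacted.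

Epsilon's end share, taken as odds and divided by w, gives an effective d/g of 0.372. Holding that ratio, a neighbouring flask, epsilon with 0.14 M of D, has w = 0.596 and a reckoned share of 18.1%; the flask gives 20.6%.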